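## Analysis of the target

The target is a depside: two benzene rings joined through one aryl ester, with no ring fusion and no stereocentre. Ring A is a 2,4-dihydroxy-6-propylbenzoyl unit whose carbonyl carbon sits between the C2 hydroxyl and the C6 propyl group. Ring B is a pentasubstituted benzoic acid with the carboxyl at C1', a methoxy group at C2', the ester oxygen at C3', a free hydroxyl at C4', hydrogen at C5' and propyl at C6'. The ester is hindered on both sides (two ortho substituents on the acyl ring, two ortho oxygens on the phenol ring), so acylation of a ring B phenol is an unattractive way to make it. The three contiguous oxygens at C2', C3' and C4' each carry a different group (methyl, acyl, hydrogen) and must be told apart. The sensitive points are the ester, which can migrate to a neighbouring phenoxide or be cleaved by nucleophiles, and the electron-rich benzoic acid of ring B, which can decarboxylate in hot acid. The three phenols and the acid are therefore best released together at the end under neutral conditions. The strategy rests on one feature: the C2'–C3'–C4' oxygen triad with C5' is a 2-acyloxy-3-oxobutanoate in disguise, and C1' (carboxyl) with C6' (propyl) is a hex-2-ynoate, so ring B can be assembled around an ester that already exists.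

## Retrosynthetic reasoning

**18 to 17.** The acid, both ring A phenols and the 4'-phenol are masked as benzyl groups, so target 18 comes from the tetrabenzyl compound 17 by one neutral hydrogenolysis. This cuts only O–benzyl bonds and leaves the depside ester and the methyl ether alone.

**17 to 15 by way of 16.** The O–CH3 bond at C2' and then the O–benzyl bond at C4' are cut. In 15 the 2'-hydroxyl is hydrogen-bonded to the neighbouring ester carbonyl and flanked on both sides, whereas the 4'-hydroxyl is free and more acidic. Benzylation with 4 can thus be directed to O-4' (giving 16) and the remaining phenol methylated (giving 17). This lets the ring-forming step deliver two unprotected phenols.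

**15 to 11 and 13.** The C1'–C2' and C5'–C6' bonds of ring B are cut. These cuts place all three contiguous oxygens on one four-carbon piece, diene 11, where they are already differentiated: C2' is the ketene acetal carbon, C3' carries the ring A aroyloxy group, and C4' is the enol ether carbon. The carboxyl and the propyl group fall on the two alkyne carbons of 13. Because 13 is at the alkyne oxidation level, the ring arrives aromatic once the methoxy group of the ketal carbon is lost, with no separate oxidation. The forward reaction must join the methylene terminus of 11 to the propyl-bearing carbon of 13 and the ketene acetal carbon to the carbon next to the ester.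

**11 to 8 by way of 9.** The two O–Si bonds are cut in turn. Keto ester 8 is silylated first at the ketone enol (9) and then, after deprotonation of the methyl group, at the ester enolate oxygen (11). Nothing in the carbon skeleton changes.

**8 to 6 and 7.** The bond cut is the one between the carboxylate oxygen and the sp3 carbon that becomes C3', not the C(=O)–O bond. Substitution at the chlorine-bearing carbon of 7 takes place away from the shielded carbonyl carbon of acid 6, so the doubly hindered depside ester is made without an acylation and before ring B exists.

**6 to 1 by way of 5 and 3.** Acid 6 is the oxidation product of aldehyde 5, which is the bis-benzyl ether (from 4) of aldehyde 3. The formyl C–C bond of 3 is cut to reveal the symmetric resorcinol 1, whose two hydroxyls direct formylation to the position that becomes C1 of ring A.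

**13 to 12 and 4.** The benzyl ester is cut to the acid 12 and the halide 4, so that the ring B carboxyl is released in the same final hydrogenolysis as the phenols.

## Alternatives that were turned down

Alternative 1: Ring B is disconnected at C1'–C6' and C2'–C3' and built at the cyclohexanedione level. In the forward sense, dibenzyl malonate A2 adds in a Michael reaction to the enone (E)-2-oxohept-3-en-1-yl 2,4-bis(benzyloxy)-6-propylbenzoate A1. The enolate of the acyloxymethyl ketone then closes onto one malonate ester in a Claisen-type step to give the enolised dione A3, which must be dehydrogenated to reach 15.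
- For it: the chemistry is robust enolate chemistry with cheap reagents and no moisture-sensitive diene. On scalability and ease of handling it is stronger than the chosen route.
- Against it: the ring closure needs stoichiometric alkoxide and passes through an α-acyloxy ketone enolate, which can transfer its acyl group to carbon or be transesterified. The two stereocentres of A3 are made only to be destroyed. The extra dehydrogenation must be done next to the electron-rich ring A with its benzylic ethers, where halogenating or quinone oxidants find other points of attack.
- Comparison: the chosen route delivers the aromatic oxidation level directly because the alkyne carries the unsaturation, and it is one operation shorter on ring B.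

Alternative 2: Ring A is disconnected at C1–C6 in a biomimetic way. The triketo aryl ester A4, made by acylating the ring B phenol A5, is folded by an intramolecular aldol reaction of chain C2 onto the C7 ketone. Dehydration and enolisation then give the ring A resorcylate A6, which needs only one hydrogenolysis to reach 18.
- For it: ring A appears with free phenols and no protecting groups. On protecting-group economy for ring A it is stronger than the chosen route.
- Against it: the aryl ester of A4 is an activated ester. Under the basic conditions needed for the aldol, C-acylation by the chain terminus or enol lactonisation of the chain would each expel the phenoxide of A5 and destroy the depside bond. The aldol mode that keeps the ester has no built-in advantage over these. The route also needs A5, a benzene with four contiguous, differentiated substituents, which is itself the hard part of the molecule and would take a separate multi-step synthesis.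
- Comparison: the chosen route never needs a free ring B phenol and forms ring B and its substitution pattern in one step from acyclic pieces.

Alternative 3: The depside carbonyl is disconnected on both sides. Ring A iodide A7, carbon monoxide A8 and phenol A5 are joined by palladium-catalysed aryloxycarbonylation (zerovalent palladium with a wide-bite-angle diphosphine and an amine base) to give A9, which is the same compound as 17.
- For it: it is convergent and modular, and all protecting groups are in place before the coupling, so no free phenol ever sits beside the ester until the last step. On convergence and on avoiding acyl migration it is stronger than the chosen route.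
- Against it: oxidative addition into the 2,6-disubstituted, electron-rich iodide A7 is slow, and the resulting acylpalladium is hindered. The nucleophile A5 is a phenol flanked by two ortho oxygens, and phenols are poorer partners than alcohols in this reaction. As in alternative 2, A5 must first be made, which moves most of the step count into the synthesis of a pentasubstituted benzene.
- Comparison: the chosen route forms the hindered ester by alkylation at an sp3 carbon, which is indifferent to the crowding around the carbonyl, and reaches 17 in nine linear steps from 1.

Key step: step 8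

Assumption: the enol ether double bonds of 9, 10 and 11 are expected as E/Z mixtures and are left undefined, because all of these carbons become aromatic carbons of ring B; 7, 8 and 14 are racemic and their stereocentres are erased later.

## Route

Step 1
Reactants: 1 5-propylbenzene-1,3-diol (5-propylresorcinol)
Product: 3 2,4-dihydroxy-6-propylbenzaldehyde, via aryl dimethyliminium chloride 2 (not isolated)
Conditions: POCl3, DMF, 0 °C to rt; then H2O, 50 °C
Reagents that add atoms: N,N-dimethylformamide, CN(C)C=O; water, O
Why: Vilsmeier–Haack formylation; as is usual for 5-alkylresorcinols the chloroiminium electrophile should attack the position para to one hydroxyl and ortho to the other rather than the position between the two hydroxyls, and hydrolysis of iminium salt 2 releases the aldehyde.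

Step 2
Reactants: 3 2,4-dihydroxy-6-propylbenzaldehyde; 4 benzyl bromide
Product: 5 2,4-bis(benzyloxy)-6-propylbenzaldehyde
Conditions: BnBr (2.5 equiv), K2CO3, DMF, 60 °C
Reagents that add atoms: benzyl bromide (4), BrCc1ccccc1
Why: Williamson ether synthesis; excess halide and warming in DMF should alkylate the hydrogen-bonded 2-hydroxyl as well as the free 4-hydroxyl.

Step 3
Reactants: 5 2,4-bis(benzyloxy)-6-propylbenzaldehyde
Product: 6 2,4-bis(benzyloxy)-6-propylbenzoic acid
Conditions: NaClO2, NaH2PO4, 2-methylbut-2-ene, t-BuOH/THF/H2O, rt
Reagents that add atoms: sodium chlorite, [Na+].[O-]Cl=O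
Why: Pinnick oxidation; chlorous acid oxidises the hindered aldehyde without touching the benzyl ethers, and the alkene scavenger removes hypochlorous acid before it can chlorinate the electron-rich ring.

Step 4
Reactants: 6 2,4-bis(benzyloxy)-6-propylbenzoic acid; 7 methyl 2-chloro-3-oxobutanoate
Product: 8 methyl 2-{[2,4-bis(benzyloxy)-6-propylbenzoyl]oxy}-3-oxobutanoate (racemic)
Conditions: Et3N, DMF, rt
Reagents that add atoms: none
Why: SN2 O-alkylation of a carboxylate by an α-chloro β-keto ester, the standard access to 2-acyloxy-3-oxobutanoates; the new bond forms at the sp3 carbon of 7, so the two ortho substituents of 6 do not slow it.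

Step 5
Reactants: 8 methyl 2-{[2,4-bis(benzyloxy)-6-propylbenzoyl]oxy}-3-oxobutanoate
Product: 9 methyl 2-{[2,4-bis(benzyloxy)-6-propylbenzoyl]oxy}-3-(trimethylsiloxy)but-2-enoate
Conditions: Me3SiCl, Et3N, toluene, rt
Reagents that add atoms: chlorotrimethylsilane, C[Si](C)(C)Cl
Why: Soft enolisation and O-silylation of a β-keto ester; the doubly activated C2–H is the only proton acidic enough for the amine base, so the ketone enol is silylated regioselectively.

Step 6
Reactants: 9 methyl 2-{[2,4-bis(benzyloxy)-6-propylbenzoyl]oxy}-3-(trimethylsiloxy)but-2-enoate
Product: 11 1-methoxy-1,3-bis(trimethylsiloxy)buta-1,3-dien-2-yl 2,4-bis(benzyloxy)-6-propylbenzoate, via lithium dienolate 10 (not isolated)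
Conditions: LiN(i-Pr)2 (LDA), THF, −78 °C; then Me3SiCl, −78 °C to rt
Reagents that add atoms: chlorotrimethylsilane, C[Si](C)(C)Cl
Why: Standard preparation of 1-alkoxy-1,3-bis(silyloxy)buta-1,3-dienes: kinetic γ-deprotonation of the silyl enol ether gives dienolate 10, which is silylated on the ester oxygen. The shielded aroyl carbonyl and the low temperature should keep the amide base and the dienolate from attacking the ester.

Step 7
Reactants: 12 hex-2-ynoic acid; 4 benzyl bromide
Product: 13 benzyl hex-2-ynoate
Conditions: BnBr, KHCO3, DMF, rt
Reagents that add atoms: benzyl bromide (4), BrCc1ccccc1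
Why: Carboxylate O-alkylation; the weak hydrogen carbonate base deprotonates only the acid, so the alkyne should not isomerise to the allene.

Step 8
Reactants: 11 1-methoxy-1,3-bis(trimethylsiloxy)buta-1,3-dien-2-yl 2,4-bis(benzyloxy)-6-propylbenzoate; 13 benzyl hex-2-ynoate
Product: 15 benzyl 3-{[2,4-bis(benzyloxy)-6-propylbenzoyl]oxy}-2,4-dihydroxy-6-propylbenzoate, via cyclohexa-1,4-diene cycloadduct 14 (not isolated)
Conditions: 13 (3 equiv), toluene, 110 °C, sealed tube; then 1 M HCl, THF, rt
Reagents that add atoms: none
Why: The reaction is a Diels–Alder cycloaddition of a 1-alkoxy-1,3-bis(silyloxy)buta-1,3-diene with an acetylenic ester followed by aromatisation, the established way of turning such dienes and alkynoates into 2,4-dihydroxybenzoates. The unsubstituted C4 methylene of 11, the terminus with the largest HOMO coefficient, bonds to the propyl-bearing β-carbon of 13 to form C5'–C6', and the ketene acetal carbon C1 bonds to the α-carbon to form C1'–C2'; whether the two bonds form in concert or by conjugate addition and then ring closure, the same regioisomer results. Ring B is thus closed by an intermolecular [4+2] event that makes both new ring bonds and gives the cyclohexa-1,4-diene 14. Its only stereocentre, the ketal carbon carrying the methoxy and silyloxy groups, forms as a racemate and needs no control because it is erased at once. Acid work-up ionises this ketal with loss of methanol, the C5' hydrogen is lost in a formal 1,4-elimination, and both silyl ethers are hydrolysed to give 15. The only selectivity required is regiochemical, and it is secured by the matched polarisation of the partners: the oxygen donors at C1 and C3 push electron density to C4 of the diene, and the ester of 13 makes its β-carbon the electrophilic site. The aroyloxy group at C2 should lower the diene HOMO only modestly, and its carbonyl is shielded by the 2-benzyloxy and 6-propyl groups, so it should neither migrate nor react. An excess of the inexpensive alkyne is used because its β-propyl group makes it a sluggish dienophile.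

Step 9
Reactants: 15 benzyl 3-{[2,4-bis(benzyloxy)-6-propylbenzoyl]oxy}-2,4-dihydroxy-6-propylbenzoate; 4 benzyl bromide
Product: 16 benzyl 4-(benzyloxy)-3-{[2,4-bis(benzyloxy)-6-propylbenzoyl]oxy}-2-hydroxy-6-propylbenzoate
Conditions: BnBr (1.05 equiv), K2CO3 (1.1 equiv), acetone, rt to 40 °C
Reagents that add atoms: benzyl bromide (4), BrCc1ccccc1
Why: Regioselective Williamson etherification of a 2,4-dihydroxybenzoate; the 4'-hydroxyl is the more acidic and accessible one, while the 2'-hydroxyl is held in a hydrogen bond to the ester carbonyl and flanked on both sides. The crowded aroyl carbonyl should resist attack by the neighbouring phenoxide.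

Step 10
Reactants: 16 benzyl 4-(benzyloxy)-3-{[2,4-bis(benzyloxy)-6-propylbenzoyl]oxy}-2-hydroxy-6-propylbenzoate
Product: 17 benzyl 4-(benzyloxy)-3-{[2,4-bis(benzyloxy)-6-propylbenzoyl]oxy}-2-methoxy-6-propylbenzoate
Conditions: MeI (excess), K2CO3, DMF, rt
Reagents that add atoms: iodomethane, CI
Why: Williamson methylation of a salicylate-type phenol; DMF breaks the hydrogen bond, and a large excess of the small electrophile should make bimolecular alkylation outrun any intramolecular acyl shift.

Step 11
Reactants: 17 benzyl 4-(benzyloxy)-3-{[2,4-bis(benzyloxy)-6-propylbenzoyl]oxy}-2-methoxy-6-propylbenzoate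
Product: 18 3-[(2,4-dihydroxy-6-propylbenzoyl)oxy]-4-hydroxy-2-methoxy-6-propylbenzoic acid (CNP0126444.0)
Conditions: H2 (1 atm), 10% Pd/C, EtOAc, rt
Reagents that add atoms: none
Why: Catalytic hydrogenolysis cleaves the three benzyl ethers and the benzyl ester in one neutral operation at room temperature, so neither acyl migration nor decarboxylation of the ring B acid is provoked.

## Compound list

1 | 5-propylbenzene-1,3-diol (5-propylresorcinol) | CCCc1cc(O)cc(O)c1 | starting material
2 | N-[(2,4-dihydroxy-6-propylphenyl)methylidene]-N-methylmethanaminium chloride | CCCc1cc(O)cc(O)c1C=[N+](C)C.[Cl-] | intermediate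
3 | 2,4-dihydroxy-6-propylbenzaldehyde | CCCc1cc(O)cc(O)c1C=O | intermediate
4 | benzyl bromide | BrCc1ccccc1 | starting material
5 | 2,4-bis(benzyloxy)-6-propylbenzaldehyde | CCCc1cc(OCc2ccccc2)cc(OCc2ccccc2)c1C=O | intermediate
6 | 2,4-bis(benzyloxy)-6-propylbenzoic acid | CCCc1cc(OCc2ccccc2)cc(OCc2ccccc2)c1C(=O)O | intermediate
7 | methyl 2-chloro-3-oxobutanoate (racemic) | CC(=O)C(Cl)C(=O)OC | starting material
8 | methyl 2-{[2,4-bis(benzyloxy)-6-propylbenzoyl]oxy}-3-oxobutanoate (racemic) | CCCc1cc(OCc2ccccc2)cc(OCc2ccccc2)c1C(=O)OC(C(C)=O)C(=O)OC | intermediate
9 | methyl 2-{[2,4-bis(benzyloxy)-6-propylbenzoyl]oxy}-3-(trimethylsiloxy)but-2-enoate (E/Z mixture) | CCCc1cc(OCc2ccccc2)cc(OCc2ccccc2)c1C(=O)OC(C(=O)OC)=C(C)O[Si](C)(C)C | intermediate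
10 | lithium 2-{[2,4-bis(benzyloxy)-6-propylbenzoyl]oxy}-1-methoxy-3-(trimethylsiloxy)buta-1,3-dien-1-olate | [Li+].[O-]C(OC)=C(OC(=O)c1c(CCC)cc(OCc2ccccc2)cc1OCc1ccccc1)C(=C)O[Si](C)(C)C | intermediate
11 | 1-methoxy-1,3-bis(trimethylsiloxy)buta-1,3-dien-2-yl 2,4-bis(benzyloxy)-6-propylbenzoate (E/Z mixture) | COC(O[Si](C)(C)C)=C(OC(=O)c1c(CCC)cc(OCc2ccccc2)cc1OCc1ccccc1)C(=C)O[Si](C)(C)C | intermediate
12 | hex-2-ynoic acid | CCCC#CC(=O)O | starting material
13 | benzyl hex-2-ynoate | CCCC#CC(=O)OCc1ccccc1 | intermediate
14 | benzyl 5-{[2,4-bis(benzyloxy)-6-propylbenzoyl]oxy}-6-methoxy-2-propyl-4,6-bis(trimethylsiloxy)cyclohexa-1,4-diene-1-carboxylate (racemic) | CCCC1=C(C(=O)OCc2ccccc2)C(OC)(O[Si](C)(C)C)C(OC(=O)c2c(CCC)cc(OCc3ccccc3)cc2OCc2ccccc2)=C(O[Si](C)(C)C)C1 | intermediate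
15 | benzyl 3-{[2,4-bis(benzyloxy)-6-propylbenzoyl]oxy}-2,4-dihydroxy-6-propylbenzoate | CCCc1cc(OCc2ccccc2)cc(OCc2ccccc2)c1C(=O)Oc1c(O)cc(CCC)c(C(=O)OCc2ccccc2)c1O | intermediate
16 | benzyl 4-(benzyloxy)-3-{[2,4-bis(benzyloxy)-6-propylbenzoyl]oxy}-2-hydroxy-6-propylbenzoate | CCCc1cc(OCc2ccccc2)cc(OCc2ccccc2)c1C(=O)Oc1c(OCc2ccccc2)cc(CCC)c(C(=O)OCc2ccccc2)c1O | intermediate
17 | benzyl 4-(benzyloxy)-3-{[2,4-bis(benzyloxy)-6-propylbenzoyl]oxy}-2-methoxy-6-propylbenzoate | CCCc1cc(OCc2ccccc2)cc(OCc2ccccc2)c1C(=O)Oc1c(OCc2ccccc2)cc(CCC)c(C(=O)OCc2ccccc2)c1OC | intermediate
18 | 3-[(2,4-dihydroxy-6-propylbenzoyl)oxy]-4-hydroxy-2-methoxy-6-propylbenzoic acid (CNP0126444.0) | CCCc1cc(O)cc(O)c1C(=O)Oc1c(O)cc(CCC)c(C(=O)O)c1OC | target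

## Step count and risks

Total step count: 11. Longest linear sequence: 10 steps (steps 1 to 6 and 8 to 11, from 1); step 7 is a one-step side branch.

**Step 8 (key step).** The most likely failure is thermal degradation of diene 11 (silyl shifts, adventitious hydrolysis) outrunning the cycloaddition, because the β-propyl group makes 13 a weak dienophile that needs prolonged heating. A second risk is elimination of the silyloxy group in place of the methoxy group from the ketal carbon, which would leave O-2' methylated one stage early; such material would still converge on 17 after benzylation at O-4'. Fallback: set out from 11 and replace the alkyne by the more reactive allenic ester benzyl hexa-2,3-dienoate F1, made by Wittig reaction of benzyl (triphenylphosphoranylidene)acetate with the ketene generated in the flask from butanoyl chloride and Et3N in CH2Cl2. The diene should add across the activated 2,3-double bond of the allene at rt to 60 °C with the same regiochemistry, giving the alkylidenecyclohexene cycloadduct F2. Acid work-up removes methanol and the silyl groups and shifts the exocyclic double bond into the ring, so the sequence comes back to the route at 15.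

**Step 6.** The most likely failures are rearrangement of the α-acyloxy dienolate by acyl transfer from oxygen to carbon, competing deprotonation at the benzylic position of the ring A propyl group, and hydrolytic loss of the diene during isolation. Fallback: set out from 8 and silylate both positions in one pot by soft enolisation with Me3SiOTf (2.2 equiv) and Et3N in Et2O at 0 °C, which never generates a lithium enolate. After removal of the ammonium salt the crude material is used directly, so the route is rejoined at 11.

**Step 9.** The most likely failure is migration of the aroyl group from O-3' to the neighbouring 4'-phenoxide before it is alkylated, or benzylation at both phenols. Fallback: set out from 15 and form the ether by a Mitsunobu reaction with benzyl alcohol, PPh3 and diisopropyl azodicarboxylate in THF at 0 °C. No alkali phenoxide is then held in solution, and the hydrogen-bonded 2'-hydroxyl reacts far more slowly under these conditions; the route is rejoined at 16.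

**Step 10.** The most likely failure is slow alkylation of the hydrogen-bonded, doubly flanked 2'-hydroxyl, which would give the 2'-phenoxide time to attack the adjacent ester carbonyl and move the aroyl group to O-2'. Fallback: set out from 16 and methylate by silver-assisted activation of the electrophile instead of phenoxide formation (Purdie methylation: MeI, Ag2O, MeCN, 40 °C, in the dark), so that no free alkali phenoxide sits beside the ester; the route is rejoined at 17.

## Further compounds

F1 | step 8 | benzyl hexa-2,3-dienoate (racemic) | CCC=C=CC(=O)OCc1ccccc1
F2 | step 8 | benzyl 3-{[2,4-bis(benzyloxy)-6-propylbenzoyl]oxy}-2-methoxy-6-propylidene-2,4-bis(trimethylsiloxy)cyclohex-3-ene-1-carboxylate (mixture of stereoisomers) | CCC=C1CC(O[Si](C)(C)C)=C(OC(=O)c2c(CCC)cc(OCc3ccccc3)cc2OCc2ccccc2)C(OC)(O[Si](C)(C)C)C1C(=O)OCc1ccccc1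
F0 | step 6 | none | none
F0 | step 9 | none | none
F0 | step 10 | none | none
A1 | alternative 1 | (E)-2-oxohept-3-en-1-yl 2,4-bis(benzyloxy)-6-propylbenzoate | CCC/C=C/C(=O)COC(=O)c1c(CCC)cc(OCc2ccccc2)cc1OCc1ccccc1
A2 | alternative 1 | dibenzyl malonate | O=C(CC(=O)OCc1ccccc1)OCc1ccccc1
A3 | alternative 1 | benzyl trans-3-{[2,4-bis(benzyloxy)-6-propylbenzoyl]oxy}-2-hydroxy-4-oxo-6-propylcyclohex-2-ene-1-carboxylate (racemic) | CCC[C@@H]1CC(=O)C(OC(=O)c2c(CCC)cc(OCc3ccccc3)cc2OCc2ccccc2)=C(O)[C@H]1C(=O)OCc1ccccc1
A4 | alternative 2 | 6-(benzyloxy)-3-[(benzyloxy)carbonyl]-2-methoxy-4-propylphenyl 3,5,7-trioxodecanoate | CCCC(=O)CC(=O)CC(=O)CC(=O)Oc1c(OCc2ccccc2)cc(CCC)c(C(=O)OCc2ccccc2)c1OC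
A5 | alternative 2 | benzyl 4-(benzyloxy)-3-hydroxy-2-methoxy-6-propylbenzoate | CCCc1cc(OCc2ccccc2)c(O)c(OC)c1C(=O)OCc1ccccc1
A6 | alternative 2 | benzyl 4-(benzyloxy)-3-[(2,4-dihydroxy-6-propylbenzoyl)oxy]-2-methoxy-6-propylbenzoate | CCCc1cc(O)cc(O)c1C(=O)Oc1c(OCc2ccccc2)cc(CCC)c(C(=O)OCc2ccccc2)c1OC
A7 | alternative 3 | 1,5-bis(benzyloxy)-2-iodo-3-propylbenzene | CCCc1cc(OCc2ccccc2)cc(OCc2ccccc2)c1I
A8 | alternative 3 | carbon monoxide | [C-]#[O+]
A9 | alternative 3 | benzyl 4-(benzyloxy)-3-{[2,4-bis(benzyloxy)-6-propylbenzoyl]oxy}-2-methoxy-6-propylbenzoate | CCCc1cc(OCc2ccccc2)cc(OCc2ccccc2)c1C(=O)Oc1c(OCc2ccccc2)cc(CCC)c(C(=O)OCc2ccccc2)c1OC
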